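**Plan**

1. Retrosynthetic cuts, in order:
   - the side-chain C1' carbinol and its bond to C5 of the core (ketone reduction; aryllithium plus an (R)-lactic N-methoxy-N-methylamide);
   - C3–CH3 back to C3–CH2CO2Et (decarboxylation);
   - the bond from C2 of the dihydrofuran ring to the dimethoxyphenyl ring, cut together with one C–H of that CH2 group, back to veratrole and a cyclopropane fused across C2–C3;
   - the cyclopropane back to a benzofuran and ethyl diazoacetate;
   - the furan ring (C3–C3a, O1–C2) back to 4-bromo-2-methoxyphenol.
2. Forward order: the core benzene ring is bought, the furan ring is closed on it, a cyclopropane is fused to C2–C3, the cyclopropane is opened by veratrole (the five-membered oxygen ring stays), the ester carbon is excised, and the side chain is joined and reduced last.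
3. Enabling feature: the ring oxygen O1 bound to C2 of the five-membered ring. Its lone pair makes the C2–C3-fused cyclopropane ester a donor–acceptor cyclopropane whose exocyclic C2–C bond ionises at C2, so the aryl group enters at C2 and the cyclopropane carbon stays on C3 as the future methyl group.
4. Helpers: the cyclopropane (temporary ring) and its ester (acceptor) are removed by the ring opening (step 4) and by hydrolysis and decarboxylation (steps 5 and 6); the bromine at C5 is the handle for the side chain.
5. Stereochemistry: C3 from the catalyst-controlled cyclopropanation; C2 from anti (inverting) attack in the ring opening, trans to C3; side-chain C2' from methyl (R)-lactate; C1' from chelation-controlled reduction (anti diol).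

Key step: step 4

Assumption: in step 3 the (R,R)-bisoxazoline is taken, by analogy with styrene and enol ethers, to deliver the (1aR,6bS) cyclopropane; if the sense of induction is the opposite, the (S,S)-ligand is used instead.

**Route**

Step 1
Reactants: 1 4-bromo-2-methoxyphenol; 2 2-bromo-1,1-diethoxyethane
Product: 3 4-bromo-1-(2,2-diethoxyethoxy)-2-methoxybenzene
Conditions: K2CO3, KI (cat.), DMF, 120 °C
Reagents that add atoms: none
Why: Williamson ether synthesis, the phenoxide displacing the primary bromide of the acetal; no stereocentre is formed.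

Step 2
Reactants: 3 4-bromo-1-(2,2-diethoxyethoxy)-2-methoxybenzene
Product: 4 5-bromo-7-methoxy-1-benzofuran
Conditions: polyphosphoric acid, toluene, 110 °C
Reagents that add atoms: none
Why: acid-mediated cyclodehydration (intramolecular Friedel–Crafts alkylation by the acetal-derived oxocarbenium ion at the only free position ortho to the ether oxygen, then loss of ethanol to aromatise the furan ring); no stereocentre is formed.

Step 3
Reactants: 4 5-bromo-7-methoxy-1-benzofuran; 5 ethyl diazoacetate
Product: 6 ethyl (1R,1aR,6bS)-5-bromo-3-methoxy-1a,6b-dihydro-1H-cyclopropa[b][1]benzofuran-1-carboxylate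
Conditions: Cu(MeCN)4PF6 (2 mol %), 2,2'-isopropylidenebis[(4R)-4-tert-butyl-2-oxazoline] (2.4 mol %), 5 (3 equiv, slow addition), CH2Cl2, 0 °C → rt
Reagents that add atoms: none
Why: asymmetric cyclopropanation by a copper carbene of the enol-ether-like C2=C3 bond of the furan ring, in which the C2-symmetric bisoxazoline ligand on monovalent copper selects the alkene face and so sets C1a and C6b (cis fusion is enforced by the ring, the ester is expected exo), while the configuration at C1 is of no consequence because this carbon becomes a CH2 group in step 4.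

Step 4
Reactants: 6 ethyl (1R,1aR,6bS)-5-bromo-3-methoxy-1a,6b-dihydro-1H-cyclopropa[b][1]benzofuran-1-carboxylate; 7 1,2-dimethoxybenzene (veratrole)
Product: 8 ethyl 2-[(2S,3S)-5-bromo-2-(3,4-dimethoxyphenyl)-7-methoxy-2,3-dihydro-1-benzofuran-3-yl]acetate
Conditions: 7 (5 equiv), Me3SiOTf (0.2 equiv), CH2Cl2, −40 → 0 °C
Reagents that add atoms: none
Why: Proposed new method: silylation of the ester carbonyl polarises the donor–acceptor cyclopropane so that the C1a–C1 bond (between the carbon that carries the ring oxygen and the carbon that carries the ester) heterolyses, the lone pair of the furan-ring oxygen stabilising the developing 2,3-dihydrobenzofuran-2-ylium centre while the ester leaves as its silyl ketene acetal; veratrole attacks this carbon through its position para to one methoxy group, and the proton lost from the arenium ion is taken up by the ketene acetal carbon, which regenerates Me3SiOTf and makes the step a 1,3-hydroarylation of a C–C bond with no by-product. The closest known reaction types are the Lewis-acid-catalysed Friedel–Crafts ring opening of donor–acceptor cyclopropanes by electron-rich arenes and the ring-opening glycosylation of ester-substituted 1,2-cyclopropanated sugars; the extension is to a benzofuran-fused mono-ester cyclopropane with a simple dialkoxybenzene as the nucleophile. No ring is closed: the three-membered ring is opened, its strain supplying the driving force, and the five-membered oxygen ring is kept. The new stereocentre C2 should be set trans to the C3 substituent because the arene enters anti to the departing cyclopropane carbon (inversion at C2 or, in the ion-pair limit, attack on the face opposite the CH2CO2Et group), whereas C3 is not touched and keeps the configuration set in step 3. The step needs cleavage of C1a–C1 in preference to C6b–C1 (secured by the stronger oxygen donor), attack through C4 of veratrole (para to a methoxy group and unhindered), and arylation that is faster than loss of the C3 proton to the aromatic benzofuran-3-ylacetate; the excess of arene, the low temperature, the absence of base and the silyl cap on the enolate oxygen are relied on for the last point.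

Step 5
Reactants: 8 ethyl 2-[(2S,3S)-5-bromo-2-(3,4-dimethoxyphenyl)-7-methoxy-2,3-dihydro-1-benzofuran-3-yl]acetate
Product: 9 2-[(2S,3S)-5-bromo-2-(3,4-dimethoxyphenyl)-7-methoxy-2,3-dihydro-1-benzofuran-3-yl]acetic acid
Conditions: LiOH·H2O, THF–MeOH–H2O, rt; then 1 M HCl to pH 3, 0 °C
Reagents that add atoms: water (as LiOH·H2O), O
Why: ester saponification (acyl substitution by hydroxide), which touches neither C2 nor C3 because neither is alpha to the carbonyl group.

Step 6
Reactants: 9 2-[(2S,3S)-5-bromo-2-(3,4-dimethoxyphenyl)-7-methoxy-2,3-dihydro-1-benzofuran-3-yl]acetic acid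
Product: 11 (2S,3S)-5-bromo-2-(3,4-dimethoxyphenyl)-7-methoxy-3-methyl-2,3-dihydro-1-benzofuran, via thiohydroxamate ester 10 (not isolated)
Conditions: 1-hydroxypyridine-2(1H)-thione, DCC, DMAP (cat.), CH2Cl2, 0 °C → rt, dark; then t-BuSH (20 equiv), hν (tungsten lamp), rt
Reagents that add atoms: none
Why: Barton reductive decarboxylation, a radical chain in which the primary alkyl radical formed by loss of CO2 is reduced by hydrogen-atom transfer from the thiol (used in large excess so that it outruns beta-scission of the C2–C3 bond), leaving both stereocentres untouched and turning the CH2CO2H group into the C3 methyl group.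

Step 7
Reactants: 12 methyl (R)-lactate
Product: 13 (2R)-2-hydroxy-N-methoxy-N-methylpropanamide
Conditions: MeNHOMe·HCl (2.5 equiv), i-PrMgCl (5 equiv), THF, −20 → 0 °C
Reagents that add atoms: N,O-dimethylhydroxylamine hydrochloride, CNOC.Cl
Why: aminolysis of the ester by the chloromagnesium amide (formation of an N-methoxy-N-methylamide), the stereocentre of the lactate being carried over unchanged because the magnesium alkoxide next to it disfavours enolisation.

Step 8
Reactants: 13 (2R)-2-hydroxy-N-methoxy-N-methylpropanamide
Product: 14 (2R)-2-[(tert-butyldimethylsilyl)oxy]-N-methoxy-N-methylpropanamide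
Conditions: TBSCl, imidazole, DMF, rt
Reagents that add atoms: tert-butyl(chloro)dimethylsilane, CC(C)(C)[Si](C)(C)Cl
Why: silyl ether protection of the secondary alcohol, which does not involve the stereocentre.

Step 9
Reactants: 11 (2S,3S)-5-bromo-2-(3,4-dimethoxyphenyl)-7-methoxy-3-methyl-2,3-dihydro-1-benzofuran; 14 (2R)-2-[(tert-butyldimethylsilyl)oxy]-N-methoxy-N-methylpropanamide
Product: 17 (2R)-2-[(tert-butyldimethylsilyl)oxy]-1-[(2S,3S)-2-(3,4-dimethoxyphenyl)-7-methoxy-3-methyl-2,3-dihydro-1-benzofuran-5-yl]propan-1-one, via aryllithium 15 (not isolated), via lithium hemiaminal 16 (not isolated)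
Conditions: n-BuLi (1.05 equiv), THF, −78 °C; then 14 (1.3 equiv), −78 → −20 °C; aq NH4Cl
Reagents that add atoms: none
Why: bromine–lithium exchange followed by Weinreb ketone synthesis, in which the chelated tetrahedral adduct prevents a second addition and the low temperature keeps the aryllithium from deprotonating C2, so that all three existing stereocentres are retained.

Step 10
Reactants: 17 (2R)-2-[(tert-butyldimethylsilyl)oxy]-1-[(2S,3S)-2-(3,4-dimethoxyphenyl)-7-methoxy-3-methyl-2,3-dihydro-1-benzofuran-5-yl]propan-1-one
Product: 18 (2R)-1-[(2S,3S)-2-(3,4-dimethoxyphenyl)-7-methoxy-3-methyl-2,3-dihydro-1-benzofuran-5-yl]-2-hydroxypropan-1-one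
Conditions: HF·pyridine, pyridine, THF, 0 °C → rt
Reagents that add atoms: none
Why: fluoride-mediated cleavage of the silyl ether under buffered conditions, which are too mild to enolise the alpha-hydroxy ketone or to ionise the benzylic C2–O bond.

Step 11
Reactants: 18 (2R)-1-[(2S,3S)-2-(3,4-dimethoxyphenyl)-7-methoxy-3-methyl-2,3-dihydro-1-benzofuran-5-yl]-2-hydroxypropan-1-one
Product: 19 (1S,2R)-1-[(2S,3S)-2-(3,4-dimethoxyphenyl)-7-methoxy-3-methyl-2,3-dihydro-1-benzofuran-5-yl]propane-1,2-diol
Conditions: Zn(BH4)2 (Et2O solution), Et2O, −30 → 0 °C; aq NH4Cl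
Reagents that add atoms: none
Why: chelation-controlled hydride reduction of an alpha-hydroxy ketone, in which zinc bridges the carbonyl and hydroxyl oxygen atoms in a five-membered chelate and hydride is delivered to the carbonyl face anti to the methyl group of the neighbouring stereocentre, which should give the anti (erythro) diol with the (1S) configuration.

**Compound list**

1 | 4-bromo-2-methoxyphenol | COc1cc(Br)ccc1O | starting material
2 | 2-bromo-1,1-diethoxyethane | CCOC(CBr)OCC | starting material
3 | 4-bromo-1-(2,2-diethoxyethoxy)-2-methoxybenzene | CCOC(COc1ccc(Br)cc1OC)OCC | intermediate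
4 | 5-bromo-7-methoxy-1-benzofuran | COc1cc(Br)cc2ccoc12 | intermediate
5 | ethyl diazoacetate | CCOC(=O)C=[N+]=[N-] | starting material
6 | ethyl (1R,1aR,6bS)-5-bromo-3-methoxy-1a,6b-dihydro-1H-cyclopropa[b][1]benzofuran-1-carboxylate | CCOC(=O)[C@H]1[C@@H]2Oc3c(OC)cc(Br)cc3[C@H]12 | intermediate
7 | 1,2-dimethoxybenzene (veratrole) | COc1ccccc1OC | starting material
8 | ethyl 2-[(2S,3S)-5-bromo-2-(3,4-dimethoxyphenyl)-7-methoxy-2,3-dihydro-1-benzofuran-3-yl]acetate | COc1ccc([C@H]2Oc3c(OC)cc(Br)cc3[C@@H]2CC(=O)OCC)cc1OC | intermediate
9 | 2-[(2S,3S)-5-bromo-2-(3,4-dimethoxyphenyl)-7-methoxy-2,3-dihydro-1-benzofuran-3-yl]acetic acid | COc1ccc([C@H]2Oc3c(OC)cc(Br)cc3[C@@H]2CC(=O)O)cc1OC | intermediate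
10 | 2-thioxopyridin-1(2H)-yl 2-[(2S,3S)-5-bromo-2-(3,4-dimethoxyphenyl)-7-methoxy-2,3-dihydro-1-benzofuran-3-yl]acetate (thiohydroxamate ester) | COc1ccc([C@H]2Oc3c(OC)cc(Br)cc3[C@@H]2CC(=O)On4ccccc4=S)cc1OC | intermediate
11 | (2S,3S)-5-bromo-2-(3,4-dimethoxyphenyl)-7-methoxy-3-methyl-2,3-dihydro-1-benzofuran | COc1ccc([C@H]2Oc3c(OC)cc(Br)cc3[C@@H]2C)cc1OC | intermediate
12 | methyl (R)-lactate | C[C@@H](O)C(=O)OC | starting material
13 | (2R)-2-hydroxy-N-methoxy-N-methylpropanamide | C[C@@H](O)C(=O)N(C)OC | intermediate
14 | (2R)-2-[(tert-butyldimethylsilyl)oxy]-N-methoxy-N-methylpropanamide | C[C@@H](O[Si](C)(C)C(C)(C)C)C(=O)N(C)OC | intermediate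
15 | [(2S,3S)-2-(3,4-dimethoxyphenyl)-7-methoxy-3-methyl-2,3-dihydro-1-benzofuran-5-yl]lithium | COc1ccc([C@H]2Oc3c(OC)cc([Li])cc3[C@@H]2C)cc1OC | intermediate
16 | lithium (2R)-2-[(tert-butyldimethylsilyl)oxy]-1-[(2S,3S)-2-(3,4-dimethoxyphenyl)-7-methoxy-3-methyl-2,3-dihydro-1-benzofuran-5-yl]-1-[methoxy(methyl)amino]propan-1-olate (tetrahedral adduct, both epimers at C1) | COc1ccc([C@H]2Oc3c(OC)cc(C(O[Li])([C@@H](C)O[Si](C)(C)C(C)(C)C)N(C)OC)cc3[C@@H]2C)cc1OC | intermediate
17 | (2R)-2-[(tert-butyldimethylsilyl)oxy]-1-[(2S,3S)-2-(3,4-dimethoxyphenyl)-7-methoxy-3-methyl-2,3-dihydro-1-benzofuran-5-yl]propan-1-one | COc1ccc([C@H]2Oc3c(OC)cc(C(=O)[C@@H](C)O[Si](C)(C)C(C)(C)C)cc3[C@@H]2C)cc1OC | intermediate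
18 | (2R)-1-[(2S,3S)-2-(3,4-dimethoxyphenyl)-7-methoxy-3-methyl-2,3-dihydro-1-benzofuran-5-yl]-2-hydroxypropan-1-one | COc1ccc([C@H]2Oc3c(OC)cc(C(=O)[C@@H](C)O)cc3[C@@H]2C)cc1OC | intermediate
19 | (1S,2R)-1-[(2S,3S)-2-(3,4-dimethoxyphenyl)-7-methoxy-3-methyl-2,3-dihydro-1-benzofuran-5-yl]propane-1,2-diol | COc1ccc([C@H]2Oc3c(OC)cc([C@H](O)[C@@H](C)O)cc3[C@@H]2C)cc1OC | target

**Step count**

Total: 11 steps. Longest linear sequence: 9 steps (steps 1 to 6, then 9 to 11); steps 7 and 8 form the side branch.

**Steps most likely to fail**

Step 4 (proposed new method). The ring-opened cation may lose the C3 proton faster than it is arylated. This would aromatise the furan ring and, if the proton returns, erode the C3 configuration. The product may also be arylated a second time after ionisation of its C2–O1 bond.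

The fallback sets out from 6 and comes back at 8. It makes the aryl–carbon bond by carbonyl addition and closes the oxygen ring afterwards.
- Hydrolytic ring opening of the 2-oxycyclopropanecarboxylate (0.5 M aq HCl, THF, rt) should give the lactol ethyl 2-[(3S)-5-bromo-2-hydroxy-7-methoxy-2,3-dihydro-1-benzofuran-3-yl]acetate F1 as both anomers.
- (3,4-Dimethoxyphenyl)magnesium bromide (3 equiv, THF, −78 → −30 °C, cold quench) should add to the aldehyde form in preference to the ester. This should give ethyl (3S)-3-(5-bromo-2-hydroxy-3-methoxyphenyl)-4-(3,4-dimethoxyphenyl)-4-hydroxybutanoate F2 as both carbinol epimers.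
- Acid-catalysed cyclodehydration (TsOH cat., CH2Cl2, 0 °C), a known closure for 1-aryl-2-(2-hydroxyaryl)propan-1-ols, should return 8. The phenol captures the benzylic cation stabilised by the dimethoxyphenyl ring, and both epimers should converge on the trans product.
- In this sequence the cationic carbon is not part of the oxygen ring when it is formed and is trapped intramolecularly, so the aromatisation channel is absent.

Step 3. Carbene transfer to the weakly nucleophilic furan double bond may be slow, so that carbene dimerisation dominates, and the facial selectivity may be insufficient.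

The fallback sets out from 4 and comes back at 6.
- Cyclopropanation with 5 under Rh2(OAc)4 catalysis (1 mol %, CH2Cl2, rt, slow addition) should give the racemic ethyl 5-bromo-3-methoxy-1a,6b-dihydro-1H-cyclopropa[b][1]benzofuran-1-carboxylate F3.
- Preparative chromatography on a chiral stationary phase then separates the (1R,1aR,6bS) enantiomer, which is 6.

Step 6. The primary radical may undergo beta-scission of the C2–C3 bond, opening the dihydrofuran ring and scrambling C2 and C3 on reclosure, in competition with hydrogen-atom transfer.

The fallback sets out from 8 and comes back at 11. It removes the carbon without a carbon radical.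
- Partial reduction of the ester (i-Bu2AlH, toluene, −78 °C) should give 2-[(2S,3S)-5-bromo-2-(3,4-dimethoxyphenyl)-7-methoxy-2,3-dihydro-1-benzofuran-3-yl]acetaldehyde F4.
- Tsuji–Wilkinson decarbonylation (RhCl(PPh3)3, 1.05 equiv, toluene, 110 °C) should then give 11. It proceeds by oxidative addition of the aldehyde C–H bond to monovalent rhodium, loss of CO from the acyl group and reductive elimination.

**Further compounds**

F1 | step 4 | ethyl 2-[(3S)-5-bromo-2-hydroxy-7-methoxy-2,3-dihydro-1-benzofuran-3-yl]acetate (both anomers) | OC1Oc2c(OC)cc(Br)cc2[C@@H]1CC(=O)OCC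
F2 | step 4 | ethyl (3S)-3-(5-bromo-2-hydroxy-3-methoxyphenyl)-4-(3,4-dimethoxyphenyl)-4-hydroxybutanoate (both epimers at C4) | CCOC(=O)C[C@@H](c1cc(Br)cc(OC)c1O)C(O)c1ccc(OC)c(OC)c1
F3 | step 3 | racemic ethyl 5-bromo-3-methoxy-1a,6b-dihydro-1H-cyclopropa[b][1]benzofuran-1-carboxylate (6 together with its (1S,1aS,6bR) enantiomer; the enantiomer is drawn) | CCOC(=O)[C@@H]1[C@H]2Oc3c(OC)cc(Br)cc3[C@@H]12
F4 | step 6 | 2-[(2S,3S)-5-bromo-2-(3,4-dimethoxyphenyl)-7-methoxy-2,3-dihydro-1-benzofuran-3-yl]acetaldehyde | COc1ccc([C@H]2Oc3c(OC)cc(Br)cc3[C@@H]2CC=O)cc1OC
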